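**Retrosynthetic overview**

1. Target 24 ← C9 silyl ether 23 (desilylation only).
2. 23 ← acyclic allene dialdehyde 20 in one operation: I2 turns the allene into a 2‑iodoallyl iodide; CrCl2 allylation closes the seven‑membered ring (C5–C6) first, then Ni/Cr alkenyl addition closes the five‑membered ring (C3–C4).
3. 20 ← aldehyde 11 + alkenyl iodide 18 (asymmetric Ni/Cr coupling, C9–C10), then Swern oxidation of two primary silyl ethers.
4. 11 ← cis‑lactone 6 (Brown syn‑crotylboration of 4‑methylpent‑3‑enal; trans α‑alkylation sets C7).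
5. 18 ← but‑3‑yn‑1‑ol via a (Z)‑2‑iodoallyl phosphate and Cu‑catalysed enantioselective SN2′ allenylation (C1).

Assumption: atom labels C1–C20 follow dictyotane numbering (C1/C5 ring fusion; C3, C6, C9 carbinols; C4=C19 and C10=C18 methylidenes; C11/C12 side chain); the target as drawn is (1R,3S,5S,6R,7S,9R,11S,12S) with a trans ring fusion.

**Route**

Step 1
Reactants: 1 4‑methylpent‑3‑en‑1‑ol
Product: 2 4‑methylpent‑3‑enal
Conditions: Dess–Martin periodinane, NaHCO3, CH2Cl2, 0 °C; solution used at once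
Reagents that add atoms: none
Why: Buffered Dess–Martin oxidation gives the β,γ‑unsaturated aldehyde under non‑basic conditions, so the trisubstituted alkene does not move into conjugation.

Step 2
Reactants: 2 4‑methylpent‑3‑enal
Product: 3 (3S,4S)‑3,7‑dimethylocta‑1,6‑dien‑4‑ol
Conditions: cis‑2‑butene, n‑BuLi, KOt‑Bu, THF, −78 → −45 °C; (+)‑Ipc2BOMe, −78 °C; BF3·OEt2; then 2, −78 °C; NaOH, H2O2
Reagents that add atoms: cis‑2‑butene, C/C=C\C
Why: Brown asymmetric crotylboration: the (Z)‑crotylborane adds through a closed chair transition state to give the syn adduct, and the isopinocampheyl groups derived from (−)‑α‑pinene select the aldehyde face that gives C12 (S) and C11 (S).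

Step 3
Reactants: 3 (3S,4S)‑3,7‑dimethylocta‑1,6‑dien‑4‑ol
Product: 5 (3S,4S)‑3,7‑dimethyloct‑6‑ene‑1,4‑diol, via bis‑boryl adduct 4 (not isolated)
Conditions: 9‑BBN (2.2 equiv), THF, 0 °C → rt; then NaOH, H2O2
Reagents that add atoms: hydrogen peroxide, OO
Why: Anti‑Markovnikov hydroboration–oxidation; 9‑BBN reacts with the monosubstituted vinyl group and leaves the trisubstituted alkene alone.

Step 4
Reactants: 5 (3S,4S)‑3,7‑dimethyloct‑6‑ene‑1,4‑diol
Product: 6 (4S,5S)‑4‑methyl‑5‑(3‑methylbut‑2‑en‑1‑yl)oxolan‑2‑one (cis lactone)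
Conditions: TEMPO (10 mol%), PhI(OAc)2 (2.5 equiv), CH2Cl2, rt
Reagents that add atoms: none
Why: Oxoammonium (TEMPO) oxidation takes the primary alcohol to the aldehyde, which closes to the lactol and is oxidised on to the γ‑lactone without touching the stereocentres or the alkene.

Step 5
Reactants: 6 (4S,5S)‑4‑methyl‑5‑(3‑methylbut‑2‑en‑1‑yl)oxolan‑2‑one
Product: 7 (3S,4S,5S)‑3‑(2,2‑dimethoxyethyl)‑4‑methyl‑5‑(3‑methylbut‑2‑en‑1‑yl)oxolan‑2‑one
Conditions: LiN(i‑Pr)2, THF, −78 °C; BrCH2CH(OMe)2, DMPU, −78 → 0 °C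
Reagents that add atoms: 2‑bromo‑1,1‑dimethoxyethane, COC(CBr)OC
Why: Lactone enolate alkylation; the electrophile enters anti to the adjacent C11 methyl group, giving the 3,4‑trans lactone and so C7 (S).

Step 6
Reactants: 7 (3S,4S,5S)‑3‑(2,2‑dimethoxyethyl)‑4‑methyl‑5‑(3‑methylbut‑2‑en‑1‑yl)oxolan‑2‑one
Product: 8 (2S,3S,4S)‑2‑(2,2‑dimethoxyethyl)‑3,7‑dimethyloct‑6‑ene‑1,4‑diol
Conditions: LiAlH4, THF, 0 °C
Reagents that add atoms: none
Why: Hydride reduction of the lactone to the 1,4‑diol; the acetal and the alkene are inert.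

Step 7
Reactants: 8 (2S,3S,4S)‑2‑(2,2‑dimethoxyethyl)‑3,7‑dimethyloct‑6‑ene‑1,4‑diol
Product: 10 (2S,3S,4S)‑2‑(2,2‑dimethoxyethyl)‑3,7‑dimethyl‑1‑[(triethylsilyl)oxy]oct‑6‑en‑4‑yl acetate, via mono‑silyl ether 9 (not isolated)
Conditions: Et3SiCl (1.05 equiv), imidazole, CH2Cl2, −78 → 0 °C; then Ac2O, DMAP, pyridine, rt
Reagents that add atoms: chlorotriethylsilane, CC[Si](Cl)(CC)CC; acetic anhydride, CC(=O)OC(C)=O
Why: The primary hydroxyl is silylated far faster than the hindered secondary one, which is then acetylated, so the C12 acetate of the target is installed before any other free hydroxyl exists.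

Step 8
Reactants: 10 (2S,3S,4S)‑2‑(2,2‑dimethoxyethyl)‑3,7‑dimethyl‑1‑[(triethylsilyl)oxy]oct‑6‑en‑4‑yl acetate
Product: 11 (2S,3S,4S)‑3,7‑dimethyl‑2‑(2‑oxoethyl)‑1‑[(triethylsilyl)oxy]oct‑6‑en‑4‑yl acetate
Conditions: Et3SiOTf, 2,4,6‑collidine, CH2Cl2, 0 °C; then H2O
Reagents that add atoms: water, O
Why: Chemoselective acetal cleavage through a collidinium intermediate under non‑protic conditions, which spares the primary silyl ether, the acetate and the alkene.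

Step 9
Reactants: 12 but‑3‑yn‑1‑ol
Product: 13 (but‑3‑yn‑1‑yloxy)triethylsilane
Conditions: Et3SiCl, imidazole, CH2Cl2, 0 °C
Reagents that add atoms: chlorotriethylsilane, CC[Si](Cl)(CC)CC
Why: Standard silylation of a primary alcohol.

Step 10
Reactants: 13 (but‑3‑yn‑1‑yloxy)triethylsilane
Product: 14 5‑[(triethylsilyl)oxy]pent‑2‑yn‑1‑ol
Conditions: n‑BuLi, THF, −78 °C; (CH2O)n, −78 °C → rt
Reagents that add atoms: formaldehyde (as paraformaldehyde), C=O
Why: Addition of the lithium acetylide to formaldehyde gives the propargylic alcohol.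

Step 11
Reactants: 14 5‑[(triethylsilyl)oxy]pent‑2‑yn‑1‑ol
Product: 16 (Z)‑2‑iodo‑5‑[(triethylsilyl)oxy]pent‑2‑en‑1‑ol, via vinylstannane 15 (not isolated)
Conditions: Bu3SnH, [(C5Me5)RuCl]4 (1.5 mol%), CH2Cl2, rt; then I2, 0 °C
Reagents that add atoms: iodine, II
Why: Hydroxyl‑directed ruthenium‑catalysed trans‑hydrostannation puts tin on the alkyne carbon next to the CH2OH group, and iododestannylation with retention gives the (Z)‑2‑iodo allylic alcohol.

Step 12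
Reactants: 16 (Z)‑2‑iodo‑5‑[(triethylsilyl)oxy]pent‑2‑en‑1‑ol
Product: 17 diethyl (Z)‑2‑iodo‑5‑[(triethylsilyl)oxy]pent‑2‑en‑1‑yl phosphate
Conditions: ClP(O)(OEt)2, Et3N, DMAP (cat.), CH2Cl2, 0 °C
Reagents that add atoms: diethyl chlorophosphate, CCOP(=O)(Cl)OCC
Why: Phosphorylation of the allylic alcohol gives the leaving group for copper‑catalysed allylic substitution.

Step 13
Reactants: 17 diethyl (Z)‑2‑iodo‑5‑[(triethylsilyl)oxy]pent‑2‑en‑1‑yl phosphate
Product: 18 triethyl{[(3R)‑3‑(1‑iodoethenyl)hexa‑4,5‑dien‑1‑yl]oxy}silane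
Conditions: allenyl–B(pin) (1.5 equiv), CuCl (5 mol%), chiral sulfonate‑bearing imidazolinium salt (carbene precursor, 6 mol%, enantiomer giving 3R), NaOMe (1.5 equiv), THF, −30 → 22 °C
Reagents that add atoms: allenylboronic acid pinacol ester, C=C=CB1OC(C)(C)C(C)(C)O1
Why: Carbene–copper‑catalysed enantioselective allylic substitution (SN2′): the allenyl group is delivered to C1, the double bond shifts to C10=C18 to leave the 1‑iodovinyl group, and the chiral ligand sets C1 (R).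

Step 14
Reactants: 11 (2S,3S,4S)‑3,7‑dimethyl‑2‑(2‑oxoethyl)‑1‑[(triethylsilyl)oxy]oct‑6‑en‑4‑yl acetate; 18 triethyl{[(3R)‑3‑(1‑iodoethenyl)hexa‑4,5‑dien‑1‑yl]oxy}silane
Product: 19 (2S,3S,4S)‑3,7‑dimethyl‑2‑[(2R,4R)‑3‑methylidene‑2‑[(triethylsilyl)oxy]‑4‑{2‑[(triethylsilyl)oxy]ethyl}hepta‑5,6‑dien‑1‑yl]‑1‑[(triethylsilyl)oxy]oct‑6‑en‑4‑yl acetate
Conditions: CrCl2 (10 mol%), chiral oxazoline–sulfonamide ligand (11 mol%, enantiomer giving 9R), 1,8‑bis(dimethylamino)naphthalene, NiCl2(2,9‑dimethyl‑1,10‑phenanthroline) (2 mol%), Mn powder, LiCl, Et3SiCl, MeCN, rt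
Reagents that add atoms: chlorotriethylsilane, CC[Si](Cl)(CC)CC
Why: Catalytic asymmetric Nozaki–Hiyama–Kishi coupling: zerovalent nickel inserts into the C–I bond, transmetalation gives an alkenylchromium that adds to the aldehyde under ligand control to set C9 (R), and Et3SiCl releases the product as its silyl ether; acetate, silyl ethers and the allene are tolerated.

Step 15
Reactants: 19 (the tris‑silyl ether above)
Product: 20 (2S,3S,4S)‑3,7‑dimethyl‑2‑[(2R,4R)‑3‑methylidene‑4‑(2‑oxoethyl)‑2‑[(triethylsilyl)oxy]hepta‑5,6‑dien‑1‑yl]‑1‑oxooct‑6‑en‑4‑yl acetate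
Conditions: (COCl)2, DMSO, CH2Cl2, −78 → −30 °C; Et3N, −78 → 0 °C
Reagents that add atoms: none
Why: Swern oxidation cleaves and oxidises the two primary triethylsilyl ethers directly to the C3 and C6 aldehydes while the secondary C9 silyl ether is kept.

Step 16
Reactants: 20 (the allene dialdehyde above)
Product: 23 (2S,3S)‑2‑[(2S,3aR,5R,7S,8R,8aS)‑2,8‑dihydroxy‑1,4‑dimethylidene‑5‑[(triethylsilyl)oxy]decahydroazulen‑7‑yl]‑6‑methylhept‑5‑en‑3‑yl acetate, via diiodide 21 (not isolated), via seven‑membered‑ring alkenyl iodide 22 (not isolated)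
Conditions: I2 (1.0 equiv), CH2Cl2, 0 °C, dark; solvent exchange; CrCl2 (8 equiv), NiCl2 (2 mol%), DMF–THF, 0.002 M, 0 °C → rt
Reagents that add atoms: none
Why: Proposed new method: I2 adds to the terminal allene to give a 2‑iodoallyl iodide (either regioisomer gives the same allylchromium), divalent chromium reduces the allylic C–I bond and the allylchromium adds through its γ‑carbon C5 to the C6 aldehyde (the only one it can reach, C3 would need a four‑membered ring) via a chair transition state in which C1 and C7 are equatorial (anti C5/C6), allylic 1,3‑strain against the C4 iodine holds C1–H in the alkene plane so the ring closes on the face away from the CH2CHO arm (trans C1/C5) and C7 reacts in the Felkin–Anh sense, after which nickel‑catalysed activation of the remaining alkenyl iodide gives an alkenylchromium that closes the five‑membered ring onto the C3 aldehyde with the chromium alkoxide pseudo‑equatorial (3S); the closest known chemistry is chromium‑mediated 2‑haloallylation of aldehydes followed by Ni/Cr alkenyl halide addition (Nozaki–Hiyama–Kishi), here run intramolecularly in one flask.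

Step 17
Reactants: 23 (the bicyclic silyl ether above)
Product: 24 (2S,3S)‑6‑methyl‑2‑[(2S,3aR,5R,7S,8R,8aS)‑2,5,8‑trihydroxy‑1,4‑dimethylidenedecahydroazulen‑7‑yl]hept‑5‑en‑3‑yl acetate (target)
Conditions: HF·pyridine, pyridine, THF, 0 °C
Reagents that add atoms: none
Why: Fluoride cleaves the secondary triethylsilyl ether without touching the acetate or the allylic alcohols.

**Compound list**

1 | 4‑methylpent‑3‑en‑1‑ol | CC(C)=CCCO | starting material
2 | 4‑methylpent‑3‑enal | CC(C)=CCC=O | intermediate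
3 | (3S,4S)‑3,7‑dimethylocta‑1,6‑dien‑4‑ol | C=C[C@H](C)[C@H](CC=C(C)C)O | intermediate
4 | (3S,4S)‑1‑(9‑borabicyclo[3.3.1]nonan‑9‑yl)‑4‑(9‑borabicyclo[3.3.1]nonan‑9‑yloxy)‑3,7‑dimethyloct‑6‑ene | C(CB1C2CCCC1CCC2)[C@H](C)[C@H](CC=C(C)C)OB1C2CCCC1CCC2 | intermediate
5 | (3S,4S)‑3,7‑dimethyloct‑6‑ene‑1,4‑diol | OCC[C@H](C)[C@H](CC=C(C)C)O | intermediate
6 | (4S,5S)‑4‑methyl‑5‑(3‑methylbut‑2‑en‑1‑yl)oxolan‑2‑one | O=C1C[C@H](C)[C@H](CC=C(C)C)O1 | intermediate
7 | (3S,4S,5S)‑3‑(2,2‑dimethoxyethyl)‑4‑methyl‑5‑(3‑methylbut‑2‑en‑1‑yl)oxolan‑2‑one | O=C1[C@@H](CC(OC)OC)[C@H](C)[C@H](CC=C(C)C)O1 | intermediate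
8 | (2S,3S,4S)‑2‑(2,2‑dimethoxyethyl)‑3,7‑dimethyloct‑6‑ene‑1,4‑diol | OC[C@@H](CC(OC)OC)[C@H](C)[C@H](CC=C(C)C)O | intermediate
9 | (2S,3S,4S)‑2‑(2,2‑dimethoxyethyl)‑3,7‑dimethyl‑1‑[(triethylsilyl)oxy]oct‑6‑en‑4‑ol | CC[Si](CC)(CC)OC[C@@H](CC(OC)OC)[C@H](C)[C@H](CC=C(C)C)O | intermediate
10 | (2S,3S,4S)‑2‑(2,2‑dimethoxyethyl)‑3,7‑dimethyl‑1‑[(triethylsilyl)oxy]oct‑6‑en‑4‑yl acetate | CC[Si](CC)(CC)OC[C@@H](CC(OC)OC)[C@H](C)[C@H](CC=C(C)C)OC(C)=O | intermediate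
11 | (2S,3S,4S)‑3,7‑dimethyl‑2‑(2‑oxoethyl)‑1‑[(triethylsilyl)oxy]oct‑6‑en‑4‑yl acetate | CC[Si](CC)(CC)OC[C@@H](CC=O)[C@H](C)[C@H](CC=C(C)C)OC(C)=O | intermediate
12 | but‑3‑yn‑1‑ol | C#CCCO | starting material
13 | (but‑3‑yn‑1‑yloxy)triethylsilane | C#CCCO[Si](CC)(CC)CC | intermediate
14 | 5‑[(triethylsilyl)oxy]pent‑2‑yn‑1‑ol | OCC#CCCO[Si](CC)(CC)CC | intermediate
15 | (Z)‑2‑(tributylstannyl)‑5‑[(triethylsilyl)oxy]pent‑2‑en‑1‑ol | OC/C(=C/CCO[Si](CC)(CC)CC)[Sn](CCCC)(CCCC)CCCC | intermediate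
16 | (Z)‑2‑iodo‑5‑[(triethylsilyl)oxy]pent‑2‑en‑1‑ol | OC/C(I)=C/CCO[Si](CC)(CC)CC | intermediate
17 | diethyl (Z)‑2‑iodo‑5‑[(triethylsilyl)oxy]pent‑2‑en‑1‑yl phosphate | CCOP(=O)(OCC)OC/C(I)=C/CCO[Si](CC)(CC)CC | intermediate
18 | triethyl{[(3R)‑3‑(1‑iodoethenyl)hexa‑4,5‑dien‑1‑yl]oxy}silane | C=C(I)[C@@H](C=C=C)CCO[Si](CC)(CC)CC | intermediate
19 | (2S,3S,4S)‑3,7‑dimethyl‑2‑[(2R,4R)‑3‑methylidene‑2‑[(triethylsilyl)oxy]‑4‑{2‑[(triethylsilyl)oxy]ethyl}hepta‑5,6‑dien‑1‑yl]‑1‑[(triethylsilyl)oxy]oct‑6‑en‑4‑yl acetate | CC[Si](CC)(CC)OCC[C@H](C=C=C)C(=C)[C@H](O[Si](CC)(CC)CC)C[C@H](CO[Si](CC)(CC)CC)[C@H](C)[C@H](CC=C(C)C)OC(C)=O | intermediate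
20 | (2S,3S,4S)‑3,7‑dimethyl‑2‑[(2R,4R)‑3‑methylidene‑4‑(2‑oxoethyl)‑2‑[(triethylsilyl)oxy]hepta‑5,6‑dien‑1‑yl]‑1‑oxooct‑6‑en‑4‑yl acetate | O=CC[C@H](C=C=C)C(=C)[C@H](O[Si](CC)(CC)CC)C[C@H](C=O)[C@H](C)[C@H](CC=C(C)C)OC(C)=O | intermediate
21 | (2S,3S,4S)‑2‑[(2R,4R)‑6,7‑diiodo‑3‑methylidene‑4‑(2‑oxoethyl)‑2‑[(triethylsilyl)oxy]hept‑5‑en‑1‑yl]‑3,7‑dimethyl‑1‑oxooct‑6‑en‑4‑yl acetate (alkene E/Z mixture) | O=CC[C@H](C=C(I)CI)C(=C)[C@H](O[Si](CC)(CC)CC)C[C@H](C=O)[C@H](C)[C@H](CC=C(C)C)OC(C)=O | intermediate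
22 | (2S,3S)‑2‑[(1S,2R,3R,4R,6R)‑2‑hydroxy‑3‑(1‑iodoethenyl)‑5‑methylidene‑4‑(2‑oxoethyl)‑6‑[(triethylsilyl)oxy]cycloheptyl]‑6‑methylhept‑5‑en‑3‑yl acetate | C=C(I)[C@H]1[C@H](O)[C@H]([C@H](C)[C@H](CC=C(C)C)OC(C)=O)C[C@@H](O[Si](CC)(CC)CC)C(=C)[C@@H]1CC=O | intermediate
23 | (2S,3S)‑2‑[(2S,3aR,5R,7S,8R,8aS)‑2,8‑dihydroxy‑1,4‑dimethylidene‑5‑[(triethylsilyl)oxy]decahydroazulen‑7‑yl]‑6‑methylhept‑5‑en‑3‑yl acetate | C=C1[C@H]2[C@H](O)[C@H]([C@H](C)[C@H](CC=C(C)C)OC(C)=O)C[C@@H](O[Si](CC)(CC)CC)C(=C)[C@@H]2C[C@@H]1O | intermediate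
24 | (2S,3S)‑6‑methyl‑2‑[(2S,3aR,5R,7S,8R,8aS)‑2,5,8‑trihydroxy‑1,4‑dimethylidenedecahydroazulen‑7‑yl]hept‑5‑en‑3‑yl acetate | C=C1[C@H]2[C@H](O)[C@H]([C@H](C)[C@H](CC=C(C)C)OC(C)=O)C[C@@H](O)C(=C)[C@@H]2C[C@@H]1O | target

**Totals**

Total step count: 17. Longest linear sequence: 12 (steps 1–8, then 14–17); the five steps to 18 (steps 9–13) run in parallel.

**Three steps most likely to fail, each with a fallback**

Step 16 (ring‑forming cascade). Iodine addition may not be clean next to the other alkenes, the 2‑iodoallylchromium may collapse back to the allene, or the seven‑membered closure may give the wrong C5/C6 diastereomer. Fallback: set out again from 20. Pd(PPh3)4‑catalysed addition of Me3Si–SnBu3 across the terminal double bond of the allene gives the allylstannane–alkenylsilane dialdehyde F1. Transmetalation with InCl3 and intramolecular γ‑allylation of the C6 aldehyde through a closed transition state gives the seven‑membered‑ring alkenylsilane alcohol F2. Iododesilylation with N‑iodosuccinimide gives 22, now isolated, and CrCl2 with catalytic NiCl2 closes the five‑membered ring to return to the route at 23. The two rings are then made in separate operations.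

Step 13 (enantioselective allenylation). The 2‑iodo substituent is outside the usual substrate range and may lower rate or selectivity. Fallback: set out from 17 and run the allenylation with an achiral catalyst (CuCl, 1,3‑dimesitylimidazolium chloride, NaOMe). This gives 18 together with its enantiomer, triethyl{[(3S)‑3‑(1‑iodoethenyl)hexa‑4,5‑dien‑1‑yl]oxy}silane F3. Coupling the mixture with 11 under the step‑14 conditions gives 19 and its C1 epimer, the (2R,4S)‑configured tris‑silyl ether F4, which are separated by chromatography; the route is rejoined at 19. Stereocontrol at C1 is then by separation of diastereomers, not by the catalyst.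

Step 5 (alkylation with a β,β‑dialkoxyethyl bromide). This electrophile is sluggish toward hindered lactone enolates. Fallback: set out from 6. Michael addition of its lithium enolate to nitroethylene gives the nitro lactone (3S,4S,5S)‑4‑methyl‑5‑(3‑methylbut‑2‑en‑1‑yl)‑3‑(2‑nitroethyl)oxolan‑2‑one F5 (addition anti to the C11 methyl; C7 can also be equilibrated to trans). A Nef reaction in methanol (NaOMe, MeOH; then H2SO4/MeOH, −40 °C) converts the nitronate directly into the dimethyl acetal and re‑closes the lactone, returning to the route at 7.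

**Further compounds**

F1 | step 16 | (2S,3S,4S)‑3,7‑dimethyl‑2‑[(2R,4R)‑3‑methylidene‑4‑(2‑oxoethyl)‑7‑(tributylstannyl)‑2‑[(triethylsilyl)oxy]‑6‑(trimethylsilyl)hept‑5‑en‑1‑yl]‑1‑oxooct‑6‑en‑4‑yl acetate | O=CC[C@H](C=C([Si](C)(C)C)C[Sn](CCCC)(CCCC)CCCC)C(=C)[C@H](O[Si](CC)(CC)CC)C[C@H](C=O)[C@H](C)[C@H](CC=C(C)C)OC(C)=O
F2 | step 16 | (2S,3S)‑2‑[(1S,2R,3R,4R,6R)‑2‑hydroxy‑5‑methylidene‑4‑(2‑oxoethyl)‑6‑[(triethylsilyl)oxy]‑3‑[1‑(trimethylsilyl)ethenyl]cycloheptyl]‑6‑methylhept‑5‑en‑3‑yl acetate | C=C([Si](C)(C)C)[C@H]1[C@H](O)[C@H]([C@H](C)[C@H](CC=C(C)C)OC(C)=O)C[C@@H](O[Si](CC)(CC)CC)C(=C)[C@@H]1CC=O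
F3 | step 13 | triethyl{[(3S)‑3‑(1‑iodoethenyl)hexa‑4,5‑dien‑1‑yl]oxy}silane | C=C(I)[C@H](C=C=C)CCO[Si](CC)(CC)CC
F4 | step 13 | (2S,3S,4S)‑3,7‑dimethyl‑2‑[(2R,4S)‑3‑methylidene‑2‑[(triethylsilyl)oxy]‑4‑{2‑[(triethylsilyl)oxy]ethyl}hepta‑5,6‑dien‑1‑yl]‑1‑[(triethylsilyl)oxy]oct‑6‑en‑4‑yl acetate | CC[Si](CC)(CC)OCC[C@@H](C=C=C)C(=C)[C@H](O[Si](CC)(CC)CC)C[C@H](CO[Si](CC)(CC)CC)[C@H](C)[C@H](CC=C(C)C)OC(C)=O
F5 | step 5 | (3S,4S,5S)‑4‑methyl‑5‑(3‑methylbut‑2‑en‑1‑yl)‑3‑(2‑nitroethyl)oxolan‑2‑one | O=C1[C@@H](CC[N+](=O)[O-])[C@H](C)[C@H](CC=C(C)C)O1
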